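Remark on the chemistry: locants C1–C7a, C8 (carboxyl carbon) and C1'–C4' (side chain) are those of the two-ring description used below, not indene locants; with them the target is (1S,3aS,4R,7R,7aR), and "β" is the face that carries the side chain on C1.

## Structural features

The target is a 3a,4,7,7a-tetrahydroindene: six-membered ring A (C1–C2=C3–C3a–C7a–C7) and five-membered ring B (C3a–C4–C5=C6–C7a) share the C3a–C7a bond in a trans fusion (H-7a β, H-3a α), and each ring holds one trisubstituted alkene. Five contiguous stereocentres run C1–C7–C7a–C3a–C4: C1 (ethyl α, dienyl β) and C7 (methyl α, CO2H β) are adjacent all-carbon quaternary centres, and the three substituents on ring B (C7 on C7a, C3 on C3a, methyl on C4) alternate faces. The side chain on C1 is a (1E,3E)-2-methyl-4-phenylbuta-1,3-dienyl group whose first carbon C1' is neopentylic. Fragile elements are the styryl diene (acid, light, oxidants, hydrogenation catalysts), the doubly allylic C3a–H and allylic C4–H (alkene migration under base or metal hydrides), and the strained trans-fused diene itself. The real difficulty is the vicinal quaternary pair C1/C7: C7 has to be set relative to C7a, and at C1 an ethyl group has to be told from an alkenyl arm of almost the same size. The key step exploits the cis relationship of C8 (on C7) and C1' (on C1): tied as a γ-lactone C8(=O)–O–C1', they leave C1 with two identical vinyl arms, and only the vinyl cis to the C7–C7a bond can meet the isopropenyl group on C3a to form C2=C3 and close ring A.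

## Logic of the disconnections

29 ⇒ 28: the C3'=C4' styryl alkene is cut first because it is the most sensitive group and is best made last. The gain is loss of the phenyl diene; the demand is an E-selective olefination of an enal that tolerates a free carboxylate.

28 ⇒ 27: the trisubstituted C1'=C2' alkene is cut back to an aldehyde on C1'. This reduces the whole side chain to one carbon on C1; the forward step must olefinate a neopentylic aldehyde flanked by two quaternary carbons with E geometry.

27 ⇒ 25: C8 and C1' are reconnected through oxygen and C1' is lowered to the alcohol level, giving the γ-lactone. This turns two cis substituents into one rigid template; the forward step must open a hindered lactone and oxidise C1' before the ring can re-close.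

25 ⇒ 24: ethyl is retraced to vinyl. C1 then derives from a carbon bearing two identical vinyl groups; the forward step must hydrogenate a monosubstituted alkene in the presence of two trisubstituted ones.

24 ⇒ 23: the C2=C3 bond is cut by retro-metathesis, opening ring A. The gain is large: C1 is no longer a stereocentre and the tricycle falls to a lactone joined to a cyclopentene by one bond. The forward step must select one of two diastereotopic vinyl groups and form a trisubstituted alkene between two hindered carbons.

23 ⇒ 22 ⇒ 21: the C5–H bond is retraced to an enol triflate and that to a silyl enol ether. This exposes the regiodefined enolate of a conjugate addition; the forward steps must keep the C5=C6 position without equilibration.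

21 ⇒ 11 + 19: the C7–C7a bond is cut as a Michael addition of a lactone enolate equivalent to a cyclopentenone. The route becomes convergent, with two fragments of similar size. Two stereocentres arise in this step, not one: C7a (face of ring B, governed by the neighbouring isopropenyl group) and C7 (mutual orientation of the two planar partners). The second must be controlled explicitly, because the later ring closure cannot correct it.

19 ⇒ 18 ⇒ 17: the C6–CH3 bond is cut to an α-iodoenone and then to the parent enone. The forward steps must run under non-basic conditions because C3a–H is doubly activated.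

17 ⇒ 16 ⇒ 12 + 13: the enone is retraced to a β-silyloxy ketone, and the C3a–C3 and C4–CH3 bonds are cut as conjugate addition and enolate methylation. All of ring B's stereochemistry then derives from the single stereocentre of 12; both new bonds must form anti to their neighbours, and methylation must be faster than enolate equilibration.

11 ⇒ 7: the lactone C–O bond is opened and the bond between the α-carbon and the divinyl carbon is cut by a retro-[3,3] shift. The quaternary divinyl carbon then comes from a trisubstituted alkene terminus; because the two vinyl groups are identical, no enolate or alkene geometry needs control.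

7 ⇒ 5 + 6 ⇒ 4 ⇒ 2 ⇒ 1: the ester is cut, the vinyl group is removed (cross-coupling), the alkenyl iodide is retraced to the alkyne (directed hydroalumination) and the silyl ether to the symmetric diol. The forward steps must place the free hydroxyl on the CH2–CH= end of the diene, which the hydroxyl-directed hydroalumination does.

## Other disconnections considered

Alternative 1: The cut is C7–C1 together with a temporary C8–C2 bond (retro [2+2]). In the forward direction a ketene generated from an acid chloride adds intramolecularly across the trisubstituted C2=C1 alkene in the bridged sense to give bicyclo[3.1.1]heptan-6-one A1, and hydroxide-induced cleavage of C8–C2 (retro-Claisen of the strained ketone) then frees the C7 carboxylate.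
- In its favour: C1 and C7 are set together in one stereospecific event from the alkene geometry, and the electronic bias of a 1,1-disubstituted distal alkene carbon favours the bridged mode. On this point the alternative is better than the chosen plan, which needs two separate events (conjugate addition for C7, metathesis for C1).
- Against it here: A1 has no ring B (C3a and C7a are methylene groups) and no C3 methyl. A trans-fused cyclopentene with three stereocentres would have to be annulated afterwards onto a ring that already carries two quaternary carbons, and the C3 silyl ether would have to become the C2=C3(Me) alkene.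
- Comparison: the mechanism is more elegant for the quaternary pair, but the structural coverage is poorer and the step count after the key step is clearly higher. The ring-fusion stereocentres, which the chosen plan takes early from one commercial stereocentre, would be the late and uncertain part.

Alternative 2: The cut is C1–C7, with C8 tied through oxygen to C3. In the forward direction the silyl ketene acetal of a δ-lactone rearranges ([3,3], boat-like, ring-contracting) through the alkenyl group on C3 to the ring A acid A2, and ring B is then closed by metathesis between the C5 vinyl and C6 isopropenyl groups.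
- In its favour: both quaternary carbons, ring A and the C2=C3 alkene arise in one intramolecular step. C7 is set inside a ring that also contains C7a, so the C7/C7a relationship is under cyclic control; on this point it is better than the chosen plan, which relies on an open transition state. The acid is also free from the start, which shortens the endgame.
- Against it here: the lactone substrate needs a tertiary allylic carbinol at C3 prone to ionisation, three contiguous stereocentres (C3a, C7a, C4) built without a ring to guide them, and a stereodefined trisubstituted alkene that distinguishes ethyl from silyloxymethyl at C1.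
- Comparison: step economy is about equal. The mechanistic risk is moved from the union to substrate assembly and to enolisation of a lactone that can eliminate. The chosen plan avoids telling the C1 arms apart altogether.

Alternative 3: The cuts are C3a–C7a, C4–C5 and C5–C6. In the forward direction an intramolecular Pauson–Khand reaction (Co2(CO)8) of a 1,7-enyne held on the γ-lactone closes rings A and B at once and gives enone A3.
- In its favour: three C–C bonds and two rings form in one step, and the (E)-propenyl geometry is transferred to the C3a/C4 relationship. In bonds and rings formed per step it is better than the chosen key step, and it uses the same lactone template idea for C1/C7.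
- Against it here: 1,7-enynes with an internal alkyne and a 1,2-disubstituted alkene are poor substrates. C1 must already be a defined stereocentre with ethyl in place. A3 has C7a as an sp2 carbon, so the trans ring fusion would have to come from a later reduction of a tetrasubstituted enone with uncertain facial outcome. C5=O must be transposed to the C5=C6 alkene and C3 still lacks its methyl and alkene.
- Comparison: the key step is more powerful, but the stereochemical burden is shifted to its aftermath and the sequence after it is longer. The chosen plan fixes C7a and C3a before the rings are joined.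

Key step: step 13

## Route

Step 1
Reactants: 1 but-2-yne-1,4-diol
Product: 2 4-(tert-butyldimethylsilyloxy)but-2-yn-1-ol
Conditions: NaH (1.0 equiv), THF, 0 → 23 °C; t-BuMe2SiCl (1.0 equiv), 23 °C
Reagents that add atoms: tert-butyldimethylsilyl chloride CC(C)(C)[Si](C)(C)Cl
Why: Monosilylation of a symmetric diol through its sparingly soluble monosodium alkoxide (O-silylation); only one hydroxyl is deprotonated, so the mono-ether should dominate.

Step 2
Reactants: 2 4-(tert-butyldimethylsilyloxy)but-2-yn-1-ol
Product: 4 (Z)-4-(tert-butyldimethylsilyloxy)-3-iodobut-2-en-1-ol, via sodium alkenylaluminate 3 (not isolated)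
Conditions: NaAlH2(OCH2CH2OMe)2, THF, 0 → 23 °C; then I2, THF, −78 → 0 °C
Reagents that add atoms: iodine II
Why: Hydroxyl-directed trans-hydroalumination of the propargylic alcohol puts aluminium on the distal alkyne carbon inside a five-membered aluminate, and iodinolysis with retention gives the (Z)-alkenyl iodide; the silyl ether is inert.

Step 3
Reactants: 4 (Z)-4-(tert-butyldimethylsilyloxy)-3-iodobut-2-en-1-ol
Product: 5 (E)-3-[(tert-butyldimethylsilyloxy)methyl]penta-2,4-dien-1-ol
Conditions: CH2=CHBF3K, PdCl2(dppf) (5 mol %), Cs2CO3, THF–H2O (9:1), 65 °C
Reagents that add atoms: potassium vinyltrifluoroborate [K+].C=C[B-](F)(F)F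
Why: Suzuki–Miyaura coupling of an alkenyl iodide with retention of geometry; the free allylic alcohol is tolerated, and the alkene geometry is in any case erased in step 5.

Step 4
Reactants: 5 (E)-3-[(tert-butyldimethylsilyloxy)methyl]penta-2,4-dien-1-ol, 6 propanoyl chloride
Product: 7 (E)-3-[(tert-butyldimethylsilyloxy)methyl]penta-2,4-dien-1-yl propanoate
Conditions: pyridine, 4-(dimethylamino)pyridine (5 mol %), CH2Cl2, 0 °C
Reagents that add atoms: none
Why: Acylation of a primary allylic alcohol with an acid chloride under nucleophilic catalysis.

Step 5
Reactants: 7 (E)-3-[(tert-butyldimethylsilyloxy)methyl]penta-2,4-dien-1-yl propanoate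
Product: 11 4,4-diethenyl-3-methyloxolan-2-one (racemic), via trimethylsilyl ketene acetal 8 (not isolated), via rearranged trimethylsilyl ester 9 (not isolated), via hydroxy acid 10 (not isolated)
Conditions: LiN(i-Pr)2, THF, −78 °C; Me3SiCl; −78 → 50 °C; then 2 M HCl, THF–MeOH, 23 °C
Reagents that add atoms: none
Why: Ireland–Claisen rearrangement: the silyl ketene acetal shifts [3,3] onto the fully substituted alkene terminus and creates a quaternary carbon with two identical vinyl groups, so neither enolate nor alkene geometry matters. Acid then removes both silyl groups and the γ-hydroxy acid lactonises spontaneously (gem-disubstituent effect); the α-stereocentre of 11 is racemic and is erased in step 10.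

Step 6
Reactants: 12 (S)-4-(tert-butyldimethylsilyloxy)cyclopent-2-en-1-one, 13 2-bromopropene
Product: 16 (2S,3R,4S)-4-(tert-butyldimethylsilyloxy)-2-methyl-3-(prop-1-en-2-yl)cyclopentan-1-one, via isopropenylmagnesium bromide 14 (not isolated), via bromomagnesium enolate 15 (not isolated)
Conditions: 13, Mg, THF, 40 °C; then 12, CuBr·SMe2 (10 mol %), THF, −78 °C; then MeI (5 equiv), HMPA, −78 → −20 °C
Reagents that add atoms: iodomethane CI
Why: Copper-catalysed 1,4-addition of the alkenyl Grignard reagent occurs anti to the silyloxy group, and the enolate is methylated anti to the new isopropenyl group (tandem conjugate addition–enolate alkylation), giving the all-trans ketone. HMPA and excess MeI are used so that C-methylation outruns enolate equilibration.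

Step 7
Reactants: 16 (2S,3R,4S)-4-(tert-butyldimethylsilyloxy)-2-methyl-3-(prop-1-en-2-yl)cyclopentan-1-one
Product: 17 (4R,5S)-5-methyl-4-(prop-1-en-2-yl)cyclopent-2-en-1-one
Conditions: DBU (1.2 equiv), CH2Cl2, −20 → 0 °C, short reaction time
Reagents that add atoms: none
Why: E1cB elimination of silanol from the β-silyloxy ketone; the two remaining stereocentres are not part of the elimination, and brief exposure at low temperature should avoid deprotonation at the doubly allylic carbon.

Step 8
Reactants: 17 (4R,5S)-5-methyl-4-(prop-1-en-2-yl)cyclopent-2-en-1-one
Product: 18 (4S,5S)-2-iodo-5-methyl-4-(prop-1-en-2-yl)cyclopent-2-en-1-one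
Conditions: I2, pyridine–CH2Cl2 (1:1), 0 → 23 °C
Reagents that add atoms: iodine II
Why: α-Iodination of the enone by pyridine addition, enolate iodination and elimination (Baylis–Hillman-type mechanism); the CIP descriptor at C4 changes only because iodine alters priorities.

Step 9
Reactants: 18 (4S,5S)-2-iodo-5-methyl-4-(prop-1-en-2-yl)cyclopent-2-en-1-one
Product: 19 (4R,5S)-2,5-dimethyl-4-(prop-1-en-2-yl)cyclopent-2-en-1-one
Conditions: MeZnCl, Pd2(dba)3 (2.5 mol %), P(2-furyl)3 (10 mol %), THF–DMF, 23 °C
Reagents that add atoms: methylzinc chloride C[Zn]Cl
Why: Negishi coupling of the α-iodoenone with a methylzinc reagent; the neutral conditions are chosen to avoid epimerisation at the doubly allylic carbon.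

Step 10
Reactants: 11 4,4-diethenyl-3-methyloxolan-2-one (racemic), 19 (4R,5S)-2,5-dimethyl-4-(prop-1-en-2-yl)cyclopent-2-en-1-one
Product: 21 (3R)-3-[(1R,4S,5R)-3-(tert-butyldimethylsilyloxy)-2,4-dimethyl-5-(prop-1-en-2-yl)cyclopent-2-en-1-yl]-4,4-diethenyl-3-methyloxolan-2-one, via tert-butyldimethylsilyl ketene acetal 20 (not isolated)
Conditions: LiN(i-Pr)2, THF, −78 °C; t-BuMe2SiCl, DMPU, −78 → 0 °C; pentane, filter, concentrate; then 19, Tf2NH (5 mol %), CH2Cl2, −78 → −40 °C; Et3N
Reagents that add atoms: tert-butyldimethylsilyl chloride CC(C)(C)[Si](C)(C)Cl
Why: Mukaiyama–Michael addition: the ketene acetal attacks the silylium-activated enone at C7a on the face opposite the adjacent isopropenyl group (sets C7a), and silyl transfer gives the C5=C6 silyl enol ether regiospecifically. C7 is set by the mutual orientation of the partners in the open transition state: the quaternary C1 should point away from ring B over H-7a, the flat silyloxy carbon C8 should lie over the C6–C5 enone π system and the small methyl toward C3a, which gives the required (R) centre. This is the least secure stereochemical element of the route.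

Step 11
Reactants: 21 (3R)-3-[(1R,4S,5R)-3-(tert-butyldimethylsilyloxy)-2,4-dimethyl-5-(prop-1-en-2-yl)cyclopent-2-en-1-yl]-4,4-diethenyl-3-methyloxolan-2-one
Product: 22 (3R)-4,4-diethenyl-3-[(1R,4S,5R)-2,4-dimethyl-5-(prop-1-en-2-yl)-3-(trifluoromethanesulfonyloxy)cyclopent-2-en-1-yl]-3-methyloxolan-2-one
Conditions: CsF, PhNTf2, DME, 23 °C
Reagents that add atoms: N-phenylbis(trifluoromethanesulfonimide) O=S(=O)(N(c1ccccc1)S(=O)(=O)C(F)(F)F)C(F)(F)F
Why: Fluoride cleaves the silyl enol ether to the caesium enolate without regiochemical scrambling and the triflimide traps it on oxygen (enol triflate formation); the lactone has no α-hydrogen and is inert.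

Step 12
Reactants: 22 (3R)-4,4-diethenyl-3-[(1R,4S,5R)-2,4-dimethyl-5-(prop-1-en-2-yl)-3-(trifluoromethanesulfonyloxy)cyclopent-2-en-1-yl]-3-methyloxolan-2-one
Product: 23 (3R)-4,4-diethenyl-3-[(1R,4R,5S)-2,4-dimethyl-5-(prop-1-en-2-yl)cyclopent-2-en-1-yl]-3-methyloxolan-2-one
Conditions: Pd(OAc)2 (5 mol %), PPh3 (10 mol %), HCO2H, n-Bu3N, DMF, 60 °C
Reagents that add atoms: none
Why: Palladium-catalysed formate reduction of the enol triflate (oxidative addition, decarboxylation of the formate, C–H reductive elimination) replaces OTf by H and fixes the C5=C6 alkene; no stereocentre is involved, and the descriptors change only through CIP priorities.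

Step 13
Reactants: 23 (3R)-4,4-diethenyl-3-[(1R,4R,5S)-2,4-dimethyl-5-(prop-1-en-2-yl)cyclopent-2-en-1-yl]-3-methyloxolan-2-one
Product: 24 tricyclic vinyl lactone (ring A closed at C2=C3; γ-lactone C8(=O)–O–C1' cis-fused across C7–C1; vinyl on C1 cis to the C7 methyl; ring B trans-fused)
Conditions: RuCl2(H2IMes)(=CH-C6H4-2-O-i-Pr) (10 mol %; H2IMes = 1,3-dimesitylimidazolidin-2-ylidene; phosphine-free second-generation catalyst), 1,4-benzoquinone (20 mol %), toluene (0.005 M), 100 °C, argon sparge
Reagents that add atoms: none
Why: The ruthenium carbene exchanges onto a vinyl group with loss of ethene, the resulting alkylidene on C2 adds intramolecularly across the isopropenyl group ([2+2] cycloaddition), and cycloreversion gives C2=C3 and a ruthenium methylidene. The closest known reaction types are ring-closing metathesis to trisubstituted cyclohexenes next to quaternary carbons and diastereotopic-group-selective metathesis at carbons bearing two vinyl groups. Ring A closes as a six-membered carbocycle, cis-fused to the lactone and trans-fused to ring B. The new stereocentre C1 is set by which vinyl is incorporated, and the controlling element is the γ-lactone: only the vinyl cis to the C7–C7a bond can reach C3. Closure through the other vinyl would fuse the lactone trans to a cyclohexene already trans-fused to ring B at the neighbouring bond, which a half-chair is not expected to accommodate, so that alkylidene should return to the pool by exchange with ethene. The untouched vinyl therefore lies cis to the C7 methyl and becomes the ethyl group. The step also needs chemoselectivity against the C5=C6 alkene (trisubstituted, unstrained, hindered) and against intermolecular metathesis (neopentylic vinyl groups, high dilution). Benzoquinone suppresses hydride-mediated alkene migration and ethene removal drives the closure.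

Step 14
Reactants: 24 tricyclic vinyl lactone
Product: 25 tricyclic ethyl lactone (as 24 with ethyl in place of vinyl on C1)
Conditions: H2 (1 atm), RhCl(PPh3)3 (5 mol %), benzene–EtOH (1:1), 23 °C
Reagents that add atoms: none
Why: Homogeneous hydrogenation with RhCl(PPh3)3 reduces the monosubstituted vinyl group and should leave the two trisubstituted ring alkenes untouched (steric selectivity of the catalyst); C1 is unaffected.

Step 15
Reactants: 25 tricyclic ethyl lactone
Product: 27 aldehyde acid in its ring form (hemiacylal: hydroxyl on C1' of the lactone; anomeric mixture), via potassium hydroxy carboxylate 26 (not isolated)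
Conditions: KOH (1.1 equiv), MeOH–H2O, 70 °C; evaporate; 2-iodoxybenzoic acid, DMSO, 23 °C; aq. Na2S2O3 then 1 M HCl
Reagents that add atoms: potassium hydroxide [K+].[OH-]
Why: Hydroxide opens the hindered lactone irreversibly to the carboxylate, which cannot re-lactonise; the hypervalent iodine reagent then oxidises the neopentylic primary alcohol to the aldehyde, and acidification gives the aldehyde acid as its hemiacylal tautomer. C7 and C1 are quaternary, so no stereocentre of the skeleton can epimerise.

Step 16
Reactants: 27 aldehyde acid in its ring form (hemiacylal)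
Product: 28 (E)-enal acid (C1 carries (E)-CH=C(CH3)CHO; free carboxylic acid on C7)
Conditions: Ph3P=C(CH3)CHO (2.5 equiv), toluene, 110 °C
Reagents that add atoms: 2-(triphenylphosphoranylidene)propanal CC(C=O)=P(c1ccccc1)(c1ccccc1)c1ccccc1
Why: Wittig olefination with a formyl-stabilised ylide: the hemiacylal is in ring–chain equilibrium with the open aldehyde (the basic ylide favours the open carboxylate), and the stabilised ylide gives the (E)-trisubstituted enal.

Step 17
Reactants: 28 (E)-enal acid
Product: 29 target acid CNP0103503.1, (1S,3aS,4R,7R,7aR) with (1E,3E)-2-methyl-4-phenylbuta-1,3-dienyl on C1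
Conditions: (EtO)2P(O)CH2Ph, NaN(SiMe3)2, THF, 0 → 23 °C; 1 M HCl
Reagents that add atoms: diethyl benzylphosphonate CCOP(=O)(Cc1ccccc1)OCC
Why: Horner–Wadsworth–Emmons olefination of the enal with the benzylphosphonate anion gives the (E)-styryl double bond; excess base keeps the acid as its carboxylate, which is released on acidic work-up.

## Compound list

1 | but-2-yne-1,4-diol | OCC#CCO | starting material
2 | 4-(tert-butyldimethylsilyloxy)but-2-yn-1-ol | OCC#CCO[Si](C)(C)C(C)(C)C | intermediate
3 | sodium alkenylaluminate (cyclic ate complex, not isolated) | [Na+].COCCO[Al-]1(OCCOC)OCC=C1CO[Si](C)(C)C(C)(C)C | intermediate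
4 | (Z)-4-(tert-butyldimethylsilyloxy)-3-iodobut-2-en-1-ol | OC/C=C(\I)CO[Si](C)(C)C(C)(C)C | intermediate
5 | (E)-3-[(tert-butyldimethylsilyloxy)methyl]penta-2,4-dien-1-ol | OC/C=C(\C=C)CO[Si](C)(C)C(C)(C)C | intermediate
6 | propanoyl chloride | CCC(=O)Cl | starting material
7 | (E)-3-[(tert-butyldimethylsilyloxy)methyl]penta-2,4-dien-1-yl propanoate | CCC(=O)OC/C=C(\C=C)CO[Si](C)(C)C(C)(C)C | intermediate
8 | trimethylsilyl ketene acetal of 7 (not isolated) | CC=C(O[Si](C)(C)C)OC/C=C(\C=C)CO[Si](C)(C)C(C)(C)C | intermediate
9 | trimethylsilyl 4-(tert-butyldimethylsilyloxy)-2-methyl-3,3-divinylbutanoate (racemic, not isolated) | CC(C(=O)O[Si](C)(C)C)C(C=C)(C=C)CO[Si](C)(C)C(C)(C)C | intermediate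
10 | 4-hydroxy-2-methyl-3,3-divinylbutanoic acid (racemic, not isolated) | CC(C(=O)O)C(C=C)(C=C)CO | intermediate
11 | 4,4-diethenyl-3-methyloxolan-2-one (racemic) | CC1C(=O)OCC1(C=C)C=C | intermediate
12 | (S)-4-(tert-butyldimethylsilyloxy)cyclopent-2-en-1-one | O=C1C=C[C@@H](O[Si](C)(C)C(C)(C)C)C1 | starting material
13 | 2-bromopropene | CC(Br)=C | starting material
14 | isopropenylmagnesium bromide (not isolated) | CC(=C)[Mg]Br | intermediate
15 | bromomagnesium enolate of the 1,4-adduct (not isolated) | Br[Mg]OC1=C[C@H](C(C)=C)[C@@H](O[Si](C)(C)C(C)(C)C)C1 | intermediate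
16 | (2S,3R,4S)-4-(tert-butyldimethylsilyloxy)-2-methyl-3-(prop-1-en-2-yl)cyclopentan-1-one | O=C1C[C@H](O[Si](C)(C)C(C)(C)C)[C@@H](C(C)=C)[C@@H]1C | intermediate
17 | (4R,5S)-5-methyl-4-(prop-1-en-2-yl)cyclopent-2-en-1-one | O=C1C=C[C@@H](C(C)=C)[C@@H]1C | intermediate
18 | (4S,5S)-2-iodo-5-methyl-4-(prop-1-en-2-yl)cyclopent-2-en-1-one | O=C1C(I)=C[C@@H](C(C)=C)[C@@H]1C | intermediate
19 | (4R,5S)-2,5-dimethyl-4-(prop-1-en-2-yl)cyclopent-2-en-1-one | O=C1C(C)=C[C@@H](C(C)=C)[C@@H]1C | intermediate
20 | tert-butyl[(4,4-diethenyl-3-methyl-4,5-dihydrofuran-2-yl)oxy]dimethylsilane (not isolated) | CC1=C(O[Si](C)(C)C(C)(C)C)OCC1(C=C)C=C | intermediate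
21 | (3R)-3-[(1R,4S,5R)-3-(tert-butyldimethylsilyloxy)-2,4-dimethyl-5-(prop-1-en-2-yl)cyclopent-2-en-1-yl]-4,4-diethenyl-3-methyloxolan-2-one | C=CC1(C=C)COC(=O)[C@]1(C)[C@H]2C(C)=C(O[Si](C)(C)C(C)(C)C)[C@@H](C)[C@@H]2C(C)=C | intermediate
22 | (3R)-4,4-diethenyl-3-[(1R,4S,5R)-2,4-dimethyl-5-(prop-1-en-2-yl)-3-(trifluoromethanesulfonyloxy)cyclopent-2-en-1-yl]-3-methyloxolan-2-one | C=CC1(C=C)COC(=O)[C@]1(C)[C@H]2C(C)=C(OS(=O)(=O)C(F)(F)F)[C@@H](C)[C@@H]2C(C)=C | intermediate
23 | (3R)-4,4-diethenyl-3-[(1R,4R,5S)-2,4-dimethyl-5-(prop-1-en-2-yl)cyclopent-2-en-1-yl]-3-methyloxolan-2-one (metathesis precursor) | C=CC1(C=C)COC(=O)[C@]1(C)[C@H]2C(C)=C[C@@H](C)[C@@H]2C(C)=C | intermediate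
24 | tricyclic vinyl lactone (rings A and B closed; vinyl on C1) | C=C[C@@]12COC(=O)[C@]1(C)[C@H]3C(C)=C[C@@H](C)[C@@H]3C(C)=C2 | intermediate
25 | tricyclic ethyl lactone | CC[C@@]12COC(=O)[C@]1(C)[C@H]3C(C)=C[C@@H](C)[C@@H]3C(C)=C2 | intermediate
26 | potassium salt of the C1'-hydroxy C8-carboxylate (not isolated) | CC[C@]1(CO)C=C(C)[C@H]2[C@H](C)C=C(C)[C@@H]2[C@@]1(C)C(=O)[O-].[K+] | intermediate
27 | aldehyde acid in its ring form (hemiacylal, anomeric mixture) | CC[C@@]12C(O)OC(=O)[C@]1(C)[C@H]3C(C)=C[C@@H](C)[C@@H]3C(C)=C2 | intermediate
28 | (E)-enal acid | CC[C@]1(/C=C(C)/C=O)C=C(C)[C@H]2[C@H](C)C=C(C)[C@@H]2[C@@]1(C)C(=O)O | intermediate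
29 | CNP0103503.1, (1S,3aS,4R,7R,7aR)-1-ethyl-3,4,6,7-tetramethyl-1-[(1E,3E)-2-methyl-4-phenylbuta-1,3-dienyl]-3a,4,7,7a-tetrahydro-1H-indene-7-carboxylic acid (locants of the ring description) | CC[C@]1(/C=C(C)/C=C/c2ccccc2)C=C(C)[C@H]2[C@H](C)C=C(C)[C@@H]2[C@@]1(C)C(=O)O | target

## Step count and least certain steps

Total: 17 steps. Longest linear sequence: 13 steps (steps 1–5 and 10–17); the cyclopentenone branch (steps 6–9) joins at step 10.

**Step 13 (key step).** The most likely failure is stalling of the ring closure. The carbene loads on a neopentylic vinyl group and must add across a 1,1-disubstituted alkene while two adjacent quaternary carbons and a trans ring fusion are locked in place, so catalyst decay and hydride-induced alkene migration can outrun cyclisation. The fallback is a relay metathesis that delivers the metal onto C3 intramolecularly; it sets out from 12 and returns at 24.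
- But-2-yn-1-ol is converted as in step 2 into (Z)-3-iodobut-2-en-1-ol F1 and O-allylated (NaH, allyl bromide, THF) to (Z)-1-(allyloxy)-3-iodobut-2-ene F2.
- Its Grignard reagent replaces 14 under the conditions of step 6 and gives the relay ketone F3.
- The operations of steps 7 to 12 are repeated unchanged and give in turn the relay enone F4, the relay iodoenone F5, the relay methyl enone F6, the relay silyl enol ether F7, the relay triflate F8 and the relay precursor F9.
- With the same ruthenium catalyst F9 should load at the unhindered allyl ether terminus and expel 2,5-dihydrofuran, leaving the carbene on C3. This carbene then only has to choose the cis vinyl group, under the same lactone control, to give 24.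

**Step 10.** The most likely failure is poor or reversed facial matching of the two planar partners at C7, because the open transition state is governed by small steric differences between the C6 and C3a flanks of the enone. Slow addition is a second possibility, since a fully substituted, neopentylic nucleophilic carbon must bond to a hindered β-carbon. The fallback makes the C7–C7a bond by an intramolecular [3,3] shift; it sets out from 19 and 9 and returns at 23.
- 19 is reduced at the carbonyl under catalyst control ((R)-1-methyl-3,3-diphenyltetrahydro-1H,3H-pyrrolo[1,2-c][1,3,2]oxazaborole, catecholborane) to (1S,4R,5S)-2,5-dimethyl-4-(prop-1-en-2-yl)cyclopent-2-en-1-ol F10.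
- 9 is taken out of step 5 by neutral aqueous work-up as 4-(tert-butyldimethylsilyloxy)-2-methyl-3,3-divinylbutanoic acid F11.
- Yamaguchi esterification (2,4,6-trichlorobenzoyl chloride, Et3N, 4-(dimethylamino)pyridine) joins them to the cyclopentenyl ester F12.
- Ireland–Claisen rearrangement (KN(SiMe3)2, Me3SiCl, toluene–THF, −78 → 80 °C) should deliver C7 to C7a on the face that carried the oxygen, anti to isopropenyl, and move the alkene to C5=C6. It gives the rearranged acid F13 without any triflate chemistry.
- Aqueous HCl in THF–MeOH then removes the silyl ether and closes the lactone to 23.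
- The configuration at C7 depends here on the ketene acetal geometry, which can be inverted by the enolisation medium (THF against THF–HMPA). This is a lever the conjugate addition does not offer.

**Step 6.** The most likely failure is proton transfer between the enolate and the methylated product before alkylation is complete. This is followed by loss of silanolate from the isomerised enolate, leading to unmethylated enone and mis-alkylation. The fallback separates the two bond formations; it sets out from 12 and returns at 17.
- The same copper-catalysed addition is quenched with aqueous NH4Cl to give (3R,4S)-4-(tert-butyldimethylsilyloxy)-3-(prop-1-en-2-yl)cyclopentan-1-one F14.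
- DBU eliminates silanol to give (S)-4-(prop-1-en-2-yl)cyclopent-2-en-1-one F15.
- Kinetic α'-deprotonation (LiN(i-Pr)2, THF, −78 °C) and methylation with MeI anti to the isopropenyl group give 17.

**Step 15.** The most likely failure is re-closure of the lactone whenever the carboxylate is protonated before the alcohol is oxidised. Over-oxidation of the hemiacylal toward the anhydride is a second possibility. The fallback oxidises a neutral ester instead of the salt; it sets out from 25 and returns at 27.
- 26 is formed as in step 15, dried and alkylated on oxygen (allyl bromide, DMF, 0 °C) to the allyl hydroxy ester F16.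
- This is oxidised at once (Dess–Martin periodinane, NaHCO3, CH2Cl2) to the allyl aldehyde ester F17.
- Deallylation (Pd(PPh3)4, morpholine, THF, 23 °C) gives 27.

**Step 16.** The most likely failure is sluggish condensation of the weakly nucleophilic stabilised ylide with an aldehyde that is neopentylic, flanked by two quaternary carbons and largely masked as the hemiacylal. Prolonged heating could also erode the alkene geometry. The fallback builds the trisubstituted alkene by hydrometalation and cross-coupling instead of carbonyl olefination; it sets out from 27 and returns at 29.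
- Ohira–Bestmann homologation (dimethyl (1-diazo-2-oxopropyl)phosphonate, K2CO3, MeOH) gives the ethynyl acid F18.
- Double deprotonation (n-BuLi, THF, −78 °C) and C-methylation with MeI give the propynyl acid F19.
- Syn-hydrozirconation with Cp2Zr(H)Cl places the metal on the less hindered, methyl-bearing carbon. Transmetalation (ZnCl2) and Negishi coupling with (E)-β-bromostyrene (Pd(PPh3)4) give 29 with both alkene geometries fixed by the mechanism.

## Further compounds

F1 | step 13 | (Z)-3-iodobut-2-en-1-ol | C/C(I)=C/CO
F2 | step 13 | (Z)-1-(allyloxy)-3-iodobut-2-ene | C/C(I)=C/COCC=C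
F3 | step 13 | relay ketone, (2S,3R,4S)-3-[(Z)-4-(allyloxy)but-2-en-2-yl]-4-(tert-butyldimethylsilyloxy)-2-methylcyclopentan-1-one | O=C1C[C@H](O[Si](C)(C)C(C)(C)C)[C@@H](/C(C)=C\COCC=C)[C@@H]1C
F4 | step 13 | relay enone, 4-[(Z)-4-(allyloxy)but-2-en-2-yl]-5-methylcyclopent-2-en-1-one (analogue of 17) | O=C1C=C[C@@H](/C(C)=C\COCC=C)[C@@H]1C
F5 | step 13 | relay iodoenone (analogue of 18) | O=C1C(I)=C[C@@H](/C(C)=C\COCC=C)[C@@H]1C
F6 | step 13 | relay methyl enone (analogue of 19) | O=C1C(C)=C[C@@H](/C(C)=C\COCC=C)[C@@H]1C
F7 | step 13 | relay silyl enol ether (analogue of 21) | C=CC1(C=C)COC(=O)[C@]1(C)[C@H]2C(C)=C(O[Si](C)(C)C(C)(C)C)[C@@H](C)[C@@H]2/C(C)=C\COCC=C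
F8 | step 13 | relay triflate (analogue of 22) | C=CC1(C=C)COC(=O)[C@]1(C)[C@H]2C(C)=C(OS(=O)(=O)C(F)(F)F)[C@@H](C)[C@@H]2/C(C)=C\COCC=C
F9 | step 13 | relay precursor (analogue of 23) | C=CC1(C=C)COC(=O)[C@]1(C)[C@H]2C(C)=C[C@@H](C)[C@@H]2/C(C)=C\COCC=C
F10 | step 10 | (1S,4R,5S)-2,5-dimethyl-4-(prop-1-en-2-yl)cyclopent-2-en-1-ol | O[C@@H]1C(C)=C[C@@H](C(C)=C)[C@@H]1C
F11 | step 10 | 4-(tert-butyldimethylsilyloxy)-2-methyl-3,3-divinylbutanoic acid (racemic) | CC(C(=O)O)C(C=C)(C=C)CO[Si](C)(C)C(C)(C)C
F12 | step 10 | cyclopentenyl ester of F11 with F10 | CC(C(=O)O[C@@H]1C(C)=C[C@@H](C(C)=C)[C@@H]1C)C(C=C)(C=C)CO[Si](C)(C)C(C)(C)C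
F13 | step 10 | rearranged acid (C7–C7a bond formed; silyl ether on C1') | C=CC(C=C)(CO[Si](C)(C)C(C)(C)C)[C@](C)(C(=O)O)[C@H]1C(C)=C[C@@H](C)[C@@H]1C(C)=C
F14 | step 6 | (3R,4S)-4-(tert-butyldimethylsilyloxy)-3-(prop-1-en-2-yl)cyclopentan-1-one | O=C1C[C@H](O[Si](C)(C)C(C)(C)C)[C@@H](C(C)=C)C1
F15 | step 6 | (S)-4-(prop-1-en-2-yl)cyclopent-2-en-1-one | O=C1C=C[C@@H](C(C)=C)C1
F16 | step 15 | allyl hydroxy ester (C1' alcohol; C8 allyl ester) | CC[C@]1(CO)C=C(C)[C@H]2[C@H](C)C=C(C)[C@@H]2[C@@]1(C)C(=O)OCC=C
F17 | step 15 | allyl aldehyde ester | CC[C@]1(C=O)C=C(C)[C@H]2[C@H](C)C=C(C)[C@@H]2[C@@]1(C)C(=O)OCC=C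
F18 | step 16 | ethynyl acid | CC[C@]1(C#C)C=C(C)[C@H]2[C@H](C)C=C(C)[C@@H]2[C@@]1(C)C(=O)O
F19 | step 16 | propynyl acid | CC[C@]1(C#CC)C=C(C)[C@H]2[C@H](C)C=C(C)[C@@H]2[C@@]1(C)C(=O)O
A1 | alternative 1 | bicyclo[3.1.1]heptan-6-one with C7 and C1 as adjacent quaternary carbons, silyl ether on C3, 4-methoxybenzyl ether on C1' | CC[C@]1(COCc4ccc(OC)cc4)[C@@H]3[C@H](O[Si](C)(C)C(C)(C)C)CC[C@@]1(C)C3=O
A2 | alternative 2 | ring A acid with both quaternary carbons, silyl ether on C1', vinyl and isopropenyl arms for ring B | CC[C@]1(CO[Si](C)(C)C(C)(C)C)C=C(C)[C@@H]([C@H](C)C=C)[C@H](C(C)=C)[C@@]1(C)C(=O)O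
A3 | alternative 3 | tricyclic lactone enone with rings A and B closed, silyl ether on C3 | CC[C@]12C[C@H](O[Si](C)(C)C(C)(C)C)[C@H]3[C@H](C)C(=O)C(C)=C3[C@@]1(C)C(=O)OC2
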